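C6 (ring B carbinol, labdane numbering) lies 1,3 to the quaternary C10 through C5 and 1,3 to the methylene-bearing C8 through C7. At ketone level C6(=O)-C5=C10 is therefore an enone with C10 as β-carbon, C8 is a masked ketone, and the arc C6-C7-C8-C9 can be folded into a cyclobutane by one extra bond, C6-C9.
Key disconnection C9-C10: ring B contracts to a 1-(cyclohexenyl)cyclobutanol. In the forward sense an O-centred radical cleaves the strained C6-C9 bond and the C9 radical returns 6-endo to C10, which expands the ring by two carbons and sets the quaternary centre and the trans-decalin.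
C5-C6: the cyclobutanol comes from a ring A vinyl iodide that already carries the C2 chloride (made from ketoisophorone) and a cyclobutanone from a ketene/ketene acetal (2+2) cycloaddition.
C12-C13: Evans syn aldol on the C12 aldehyde. The succinimide is closed last with ammonia.
Ring order: ring A (bought), cyclobutane (temporary), ring B (key step), succinimide.

Key step: step 8

Remark: labdane numbering is used for all intermediates (ring A = C1-C5 plus C10, ring B = C5-C10, C17 = exocyclic methylene carbon, C11-C16 = side chain plus imide); the target SMILES reads as 2α-Cl, 5α-H, 6β-OH, 9α-H, 10β-CH3, 12S, 13R.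

Step 1
Reactants: 1 ketoisophorone (2,6,6-trimethylcyclohex-2-ene-1,4-dione)
Product: 2 (4R)-4-hydroxy-2,6,6-trimethylcyclohex-2-en-1-one
Conditions: RuCl[(R,R)-TsDPEN](p-cymene) (cat.), KOH (cat.), i-PrOH, rt
Reagents that add atoms: none
Why: Noyori asymmetric transfer hydrogenation should reduce only the unhindered carbonyl (the other is flanked by the gem-dimethyl carbon and the methyl-bearing alkene carbon) and, with the alkene side of the ketone playing the part of the aryl group in the usual model, the (R,R) ligand should set the (R) carbinol, the future C2.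

Step 2
Reactants: 2 (4R)-4-hydroxy-2,6,6-trimethylcyclohex-2-en-1-one
Product: 3 (4S)-4-hydroxy-2,2,6-trimethylcyclohexan-1-one (epimers at the methyl-bearing carbon)
Conditions: H2 (1 atm), Pd/C, EtOAc, rt
Reagents that add atoms: none
Why: Heterogeneous catalytic hydrogenation saturates the enone C=C without touching the carbinol centre; the new methyl-bearing centre forms as an epimer mixture that is irrelevant because it returns to sp2 in step 4.

Step 3
Reactants: 3 (4S)-4-hydroxy-2,2,6-trimethylcyclohexan-1-one
Product: 4 hydrazone of 3
Conditions: N2H4·H2O, Et3N, EtOH, reflux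
Reagents that add atoms: hydrazine NN
Why: Hydrazone condensation, which works on 2,2,6-trialkylcyclohexanones under forcing conditions; the remote secondary alcohol is inert.

Step 4
Reactants: 4 hydrazone of 3
Product: 5 (1S)-4-iodo-3,5,5-trimethylcyclohex-3-en-1-ol
Conditions: I2, 1,1,3,3-tetramethylguanidine, Et2O/THF, 0 °C to rt
Reagents that add atoms: iodine [I][I]
Why: Barton vinyl iodide synthesis: oxidation of the hydrazone and loss of nitrogen lead to an iodinated stage that can lose a proton only from the methyl-bearing α-carbon (the other α-carbon is quaternary), so a single tetrasubstituted vinyl iodide should result.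

Step 5
Reactants: 5 (1S)-4-iodo-3,5,5-trimethylcyclohex-3-en-1-ol
Product: 6 (5R)-5-chloro-2-iodo-1,3,3-trimethylcyclohex-1-ene
Conditions: PPh3, CCl4, CH2Cl2, 0 °C to rt
Reagents that add atoms: tetrachloromethane ClC(Cl)(Cl)Cl
Why: Appel reaction: SN2 displacement of the alkoxyphosphonium ion by chloride inverts the carbinol centre and installs the C2 chloride in its final configuration, the iodine-bearing alkene being too electron-poor for homoallylic participation.

Step 6
Reactants: 7 4-bromobutanoyl chloride; 8 1,1-diethoxyethene
Product: 10 2-(2-bromoethyl)-3,3-diethoxycyclobutan-1-one (racemic), via (2-bromoethyl)ketene 9 (not isolated)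
Conditions: i-Pr2NEt, Et2O, reflux, slow addition of 7
Reagents that add atoms: none
Why: Dehydrochlorination gives the aldoketene, which is trapped in a thermal ketene/ketene acetal (2+2) cycloaddition; the nucleophilic CH2 terminus of 8 bonds to the ketene carbonyl carbon and the dialkoxy-stabilised cation closes on the ketene α-carbon, which fixes the 2-alkyl-3,3-dialkoxy pattern (the racemic stereocentre is erased in step 8).

Step 7
Reactants: 6 (5R)-5-chloro-2-iodo-1,3,3-trimethylcyclohex-1-ene; 10 2-(2-bromoethyl)-3,3-diethoxycyclobutan-1-one
Product: 13 2-(2-bromoethyl)-1-[(4R)-4-chloro-2,6,6-trimethylcyclohex-1-en-1-yl]-3,3-diethoxycyclobutan-1-ol (diastereomer mixture at the cyclobutane centres), via vinyllithium 11 (not isolated), via organocerium dichloride 12 (not isolated)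
Conditions: t-BuLi (2 equiv), Et2O, -78 °C; CeCl3, THF, -78 °C; 10, -78 °C; then H2O
Reagents that add atoms: none
Why: Iodine-lithium exchange (faster than any reaction of the alkyl halides at -78 °C), transmetalation to the weakly basic organocerium reagent and 1,2-addition to the strained, highly electrophilic cyclobutanone should outrun enolisation and β-elimination of ethoxide; both new cyclobutane stereocentres are inconsequential.

Step 8
Reactants: 13 2-(2-bromoethyl)-1-[(4R)-4-chloro-2,6,6-trimethylcyclohex-1-en-1-yl]-3,3-diethoxycyclobutan-1-ol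
Product: 14 12-bromo-2α-chloro-8,8-diethoxy-13,14,15,16,17-pentanorlabdan-6-one (trans-decalone, 5α-H, 9α-H, 10β-CH3)
Conditions: [Ir(dF(CF3)ppy)2(5,5'-d(CF3)bpy)]PF6 (2 mol %), 2,4,6-collidine, PhCF3 (high dilution), blue LEDs, rt, argon
Reagents that add atoms: none
Why: Proposed new method: proton-coupled electron transfer from the tertiary O-H bond of 13 to the photoexcited iridium complex and collidine (directly or by way of the radical cation of the adjacent tetrasubstituted alkene) should give the cyclobutyloxy radical, whose ring strain drives β-scission of the more substituted C6-C9 bond and so unmasks the C6(=O)-C5=C10 enone together with a tethered, nucleophilic secondary C9 radical; this radical adds to the β-carbon C10, and the tertiary α-keto radical at C5 is reduced by the divalent iridium complex and protonated by collidinium, which makes the step a redox-neutral isomerisation. The closest known reaction type is the photocatalytic alkoxy-radical ring expansion of 1-alkenylcycloalkanols by two carbons (β-scission, then endo Giese-type return of the alkyl radical to the liberated enone), which has not been shown for a fully substituted β-carbon embedded in a second ring. Ring B closes in the 6-endo-trig mode, the 5-exo alternative at C5 being polarity-mismatched and blocked by the quaternary C4 next to it. C10 is controlled by C2: in the ring A half-chair with equatorial chlorine the radical attacks anti to the pseudoaxial C4 methyl, the only trajectory that leads to a chair ring A with axial C10 methyl and equatorial chlorine, whereas the other face would force chlorine syn-axial to two methyl groups. C9 is set by a chair-like transition state with the bromoethyl chain pseudoequatorial (and stays correctable next to the later C8 ketone), and C5 by protonation of the enolate from the α face opposite the two axial methyl groups, which is also the thermodynamic trans-decalone. The selectivities needed are C6-C9 over C6-C7 scission (secondary over primary radical) and cyclisation over premature hydrogen capture (no thiol or other hydrogen-atom donor is present), and because both cyclobutane stereocentres are erased the diastereomer mixture converges.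

Step 9
Reactants: 14 12-bromo-2α-chloro-8,8-diethoxy-13,14,15,16,17-pentanorlabdan-6-one
Product: 15 12-bromo-2α-chloro-8,8-diethoxy-13,14,15,16,17-pentanorlabdan-6β-ol
Conditions: DIBAL-H, CH2Cl2, -78 to -20 °C; then H2O
Reagents that add atoms: none
Why: Hydride reduction of a hindered ketone: the β face of C6 is closed by the two syn-axial methyl groups on C4 and C10, so DIBAL-H attacks from the α face and should give the axial 6β alcohol, while the ketal and both alkyl halides survive.

Step 10
Reactants: 15 12-bromo-2α-chloro-8,8-diethoxy-13,14,15,16,17-pentanorlabdan-6β-ol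
Product: 16 12-bromo-2α-chloro-6β-hydroxy-13,14,15,16,17-pentanorlabdan-8-one
Conditions: p-TsOH·H2O (cat.), acetone/H2O, rt
Reagents that add atoms: water O
Why: Acid-catalysed ketal hydrolysis, accelerated by relief of the syn-axial ethoxy/C10-methyl interaction and mild enough to leave the β-hydroxy ketone undehydrated; enolisation toward C9 lets any axial side-chain epimer settle in the equatorial 9β arrangement.

Step 11
Reactants: 16 12-bromo-2α-chloro-6β-hydroxy-13,14,15,16,17-pentanorlabdan-8-one
Product: 17 12-bromo-2α-chloro-13,14,15,16-tetranorlabd-8(17)-en-6β-ol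
Conditions: Zn, CH2Br2, TiCl4, THF, -40 to 5 °C (pre-formed reagent); then 16, CH2Cl2, 0 °C to rt
Reagents that add atoms: dibromomethane BrCBr
Why: Takai-Lombardo methylenation: the non-basic gem-dimetallic reagent converts hindered, enolisable ketones into methylene compounds without epimerisation at C9, retro-aldol cleavage or β-elimination, and tolerates the free hindered alcohol.

Step 12
Reactants: 17 12-bromo-2α-chloro-13,14,15,16-tetranorlabd-8(17)-en-6β-ol
Product: 18 2α-chloro-6β-hydroxy-13,14,15,16-tetranorlabd-8(17)-en-12-al
Conditions: Me3NO (anhydrous), NaHCO3, DMSO, rt to 40 °C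
Reagents that add atoms: trimethylamine N-oxide C[N+](C)(C)[O-]
Why: Ganem oxidation (amine N-oxide variant of the Kornblum oxidation): SN2 attack of the N-oxide oxygen on the primary bromide and base-induced loss of trimethylamine give the aldehyde; the hindered secondary chloride, the axial alcohol and the alkene do not react.

Step 13
Reactants: 19 (4R)-4-benzyl-1,3-oxazolidin-2-one; 20 methyl 4-chloro-4-oxobutanoate
Product: 21 methyl 4-[(4R)-4-benzyl-2-oxo-1,3-oxazolidin-3-yl]-4-oxobutanoate
Conditions: Et3N, DMAP (cat.), CH2Cl2, 0 °C to rt
Reagents that add atoms: none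
Why: N-acylation of the oxazolidinone by the acid chloride under DMAP catalysis, a standard route to Evans imides.

Step 14
Reactants: 21 methyl 4-[(4R)-4-benzyl-2-oxo-1,3-oxazolidin-3-yl]-4-oxobutanoate; 18 2α-chloro-6β-hydroxy-13,14,15,16-tetranorlabd-8(17)-en-12-al
Product: 23 syn-aldol adduct methyl (3R,4S)-3-{[(4R)-4-benzyl-2-oxo-1,3-oxazolidin-3-yl]carbonyl}-4-hydroxy-5-(decalinyl)pentanoate (12S and 13R in labdane numbering), via dibutylboron Z-enolate 22 (not isolated)
Conditions: Bu2BOTf, Et3N, CH2Cl2, -78 to 0 °C (excess enolate); 18, -78 to 0 °C; then pH 7 buffer, MeOH, H2O2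
Reagents that add atoms: none
Why: Evans syn aldol reaction: soft enolisation takes place at the imide and not at the ester, the Z-boron enolate reacts through a Zimmerman-Traxler chair on the face opposite the benzyl group, and the (R)-auxiliary thus sets 12S and 13R irrespective of the remote decalin centres; the shielded 6β-OH at most consumes excess enolate.

Step 15
Reactants: 23 syn-aldol adduct
Product: 25 haterumaimide F, via hydroxy amide ester 24 (not isolated)
Conditions: NH3 (7 M in MeOH), 0 °C to rt
Reagents that add atoms: ammonia N
Why: Ammonolysis of the activated exocyclic imide carbonyl releases the auxiliary, and the primary amide then closes onto the methyl ester in a 5-exo-trig, aspartimide-type cyclisation to the succinimide; the conditions are too mild to epimerise C13, to trigger retro-aldol cleavage or to displace the chloride.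

Compound list
1 | ketoisophorone (2,6,6-trimethylcyclohex-2-ene-1,4-dione) | CC1=CC(=O)CC(C)(C)C1=O | starting material
2 | (4R)-4-hydroxy-2,6,6-trimethylcyclohex-2-en-1-one | CC1=C[C@H](O)CC(C)(C)C1=O | intermediate
3 | (4S)-4-hydroxy-2,2,6-trimethylcyclohexan-1-one (C6 epimers) | CC1C[C@H](O)CC(C)(C)C1=O | intermediate
4 | hydrazone of 3 | CC1C[C@H](O)CC(C)(C)C1=NN | intermediate
5 | (1S)-4-iodo-3,5,5-trimethylcyclohex-3-en-1-ol | IC1=C(C)C[C@H](O)CC1(C)C | intermediate
6 | (5R)-5-chloro-2-iodo-1,3,3-trimethylcyclohex-1-ene | IC1=C(C)C[C@@H](Cl)CC1(C)C | intermediate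
7 | 4-bromobutanoyl chloride | O=C(Cl)CCCBr | starting material
8 | 1,1-diethoxyethene | C=C(OCC)OCC | starting material
9 | (2-bromoethyl)ketene (4-bromobut-1-en-1-one) | O=C=CCCBr | intermediate
10 | 2-(2-bromoethyl)-3,3-diethoxycyclobutan-1-one (racemic) | O=C1CC(OCC)(OCC)C1CCBr | intermediate
11 | [(4R)-4-chloro-2,6,6-trimethylcyclohex-1-en-1-yl]lithium | [Li]C1=C(C)C[C@@H](Cl)CC1(C)C | intermediate
12 | dichloro[(4R)-4-chloro-2,6,6-trimethylcyclohex-1-en-1-yl]cerium | Cl[Ce](Cl)C1=C(C)C[C@@H](Cl)CC1(C)C | intermediate
13 | 2-(2-bromoethyl)-1-[(4R)-4-chloro-2,6,6-trimethylcyclohex-1-en-1-yl]-3,3-diethoxycyclobutan-1-ol (cyclobutane centres undefined) | OC1(CC(OCC)(OCC)C1CCBr)C1=C(C)C[C@@H](Cl)CC1(C)C | intermediate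
14 | 12-bromo-2α-chloro-8,8-diethoxy-13,14,15,16,17-pentanorlabdan-6-one | CCOC1(OCC)CC(=O)[C@H]2C(C)(C)C[C@H](Cl)C[C@]2(C)[C@H]1CCBr | intermediate
15 | 12-bromo-2α-chloro-8,8-diethoxy-13,14,15,16,17-pentanorlabdan-6β-ol | CCOC1(OCC)C[C@@H](O)[C@H]2C(C)(C)C[C@H](Cl)C[C@]2(C)[C@H]1CCBr | intermediate
16 | 12-bromo-2α-chloro-6β-hydroxy-13,14,15,16,17-pentanorlabdan-8-one | O=C1C[C@@H](O)[C@H]2C(C)(C)C[C@H](Cl)C[C@]2(C)[C@H]1CCBr | intermediate
17 | 12-bromo-2α-chloro-13,14,15,16-tetranorlabd-8(17)-en-6β-ol | C=C1C[C@@H](O)[C@H]2C(C)(C)C[C@H](Cl)C[C@]2(C)[C@H]1CCBr | intermediate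
18 | 2α-chloro-6β-hydroxy-13,14,15,16-tetranorlabd-8(17)-en-12-al | C=C1C[C@@H](O)[C@H]2C(C)(C)C[C@H](Cl)C[C@]2(C)[C@H]1CC=O | intermediate
19 | (4R)-4-benzyl-1,3-oxazolidin-2-one | O=C1N[C@H](Cc2ccccc2)CO1 | starting material
20 | methyl 4-chloro-4-oxobutanoate | COC(=O)CCC(=O)Cl | starting material
21 | methyl 4-[(4R)-4-benzyl-2-oxo-1,3-oxazolidin-3-yl]-4-oxobutanoate | COC(=O)CCC(=O)N1C(=O)OC[C@H]1Cc1ccccc1 | intermediate
22 | dibutylboron Z-enolate of 21 | COC(=O)C/C=C(\OB(CCCC)CCCC)N1C(=O)OC[C@H]1Cc1ccccc1 | intermediate
23 | syn-aldol adduct (12S,13R) carrying the auxiliary on C16 and the methyl ester on C15 | C=C1C[C@@H](O)[C@H]2C(C)(C)C[C@H](Cl)C[C@]2(C)[C@H]1C[C@H](O)[C@@H](CC(=O)OC)C(=O)N1C(=O)OC[C@H]1Cc1ccccc1 | intermediate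
24 | hydroxy amide ester (C16 carboxamide, C15 methyl ester) | C=C1C[C@@H](O)[C@H]2C(C)(C)C[C@H](Cl)C[C@]2(C)[C@H]1C[C@H](O)[C@@H](CC(=O)OC)C(N)=O | intermediate
25 | haterumaimide F | C=C1C[C@@H](O)[C@H]2C(C)(C)C[C@H](Cl)C[C@]2(C)[C@H]1C[C@H](O)[C@H]1CC(=O)NC1=O | target

Total step count: 15. Longest linear sequence: 13 steps (steps 1-5, 7-12, 14, 15).

Steps most likely to fail

Step 8. The open-chain C9 radical may add too slowly to the fully substituted C10. Hydrogen capture, unproductive oxidation of the tetrasubstituted alkene, or stalled catalyst turnover at the hindered C5 radical could then take over. The fallback uses known chemistry, sets out from 13 and comes back at 14; it separates radical generation from the cyclisation. Suárez hypoiodite fragmentation of 13 (PhI(OAc)2, I2, visible light, CH2Cl2) should give the ring-opened γ-iodo enone 6-bromo-1-[(4R)-4-chloro-2,6,6-trimethylcyclohex-1-en-1-yl]-3,3-diethoxy-4-iodohexan-1-one F1. A tin hydride chain (Bu3SnH by syringe pump, Et3B/air, benzene, high dilution) abstracts the secondary iodine far faster than the primary bromine and should run the reductive 6-endo radical cyclisation to 14.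

Step 11. Attack at the hindered C8 carbonyl may be sluggish, which leaves time for Lewis-acid-induced dehydration of the β-hydroxy ketone. The fallback sets out from 16 and comes back at 17; it replaces one-step methylenation by addition and elimination. Excess Me3SiCH2Li/CeCl3 adds to the C8 ketone to give the β-hydroxysilane 12-bromo-2α-chloro-8-(trimethylsilylmethyl)-13,14,15,16,17-pentanorlabdane-6β,8-diol F2. An acid-induced Peterson elimination (HF, MeCN) then returns to 17.

Step 5. E2 elimination to the cyclohexadiene, and partial loss of inversion through homoallylic participation of the ring alkene, may compete with the SN2 displacement. The fallback sets out from 3 and comes back at 6; the chlorination is moved to the saturated stage, where no alkene can take part. Appel reaction of 3 gives (4R)-4-chloro-2,2,6-trimethylcyclohexan-1-one F3, condensation with hydrazine gives its hydrazone F4, and Barton iodination (I2, tetramethylguanidine) returns to 6.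

Further compounds
F1 | step 8 | 6-bromo-1-[(4R)-4-chloro-2,6,6-trimethylcyclohex-1-en-1-yl]-3,3-diethoxy-4-iodohexan-1-one (iodide centre undefined) | O=C(CC(OCC)(OCC)C(I)CCBr)C1=C(C)C[C@@H](Cl)CC1(C)C
F2 | step 11 | 12-bromo-2α-chloro-8-(trimethylsilylmethyl)-13,14,15,16,17-pentanorlabdane-6β,8-diol (C8 undefined) | C[Si](C)(C)CC1(O)C[C@@H](O)[C@H]2C(C)(C)C[C@H](Cl)C[C@]2(C)[C@H]1CCBr
F3 | step 5 | (4R)-4-chloro-2,2,6-trimethylcyclohexan-1-one (C6 epimers) | CC1C[C@@H](Cl)CC(C)(C)C1=O
F4 | step 5 | hydrazone of F3 | CC1C[C@@H](Cl)CC(C)(C)C1=NN
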